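**Retrosynthetic overview**
- Sargachromanol C ⇐ global desilylation ⇐ B-alkyl Suzuki–Miyaura coupling (C2'–C3') of hydroborated (S)-2-vinylchroman 13 with (E)-vinyl iodide 23.
- 13 ⇐ chroman-2-carbaldehyde 12 ⇐ glycol cleavage of diol 11 ⇐ 6-exo phenol opening (inversion) of a (2S,3R)-epoxy alcohol ⇐ catalytic Sharpless epoxidation of (Z)-allylic alcohol 8.
- 8 ⇐ B-alkyl Suzuki of styrene 5 (from 2-methylhydroquinone) with (Z)-3-iodobut-2-en-1-ol.
- 23 ⇐ isopropylidene Wittig ⇐ ketoreductase reduction of β-keto ester 19 (sets C9') ⇐ Masamune homologation, stabilised Wittig, Negishi carboalumination of pent-4-yn-1-ol.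
- Rings: the arene is bought (2-methylhydroquinone); the only ring formed is the dihydropyran of the chroman (step 9).

Assumption: the (R)-selective ketoreductase for step 17 is taken from a commercial KRED screening panel; all other reagents are commercial.

**Chroman fragment**

Step 1
Reactants: 1, 2-methylhydroquinone
Product: 2, 2-methyl-4-[(triisopropylsilyl)oxy]phenol
Conditions: TIPSCl (1.05 eq), imidazole, DMF, 0 °C → rt
Reagents that add atoms: triisopropylsilyl chloride, CC(C)[Si](Cl)(C(C)C)C(C)C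
Why: Regioselective O-silylation; the bulky silyl chloride takes the unhindered 4-OH and leaves the methyl-flanked 1-OH free (minor isomer and bis-ether removed by chromatography).

Step 2
Reactants: 2
Product: 3, 2-hydroxy-3-methyl-5-[(triisopropylsilyl)oxy]benzaldehyde
Conditions: MgCl2, Et3N, (CH2O)n, MeCN, reflux
Reagents that add atoms: paraformaldehyde (formaldehyde), C=O
Why: Mg-phenoxide-directed ortho-formylation (Casnati–Skattebøl) can only occur at the single free ortho position of the free phenol.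

Step 3
Reactants: 3
Product: 4, 2-(benzyloxy)-3-methyl-5-[(triisopropylsilyl)oxy]benzaldehyde
Conditions: BnBr, K2CO3, DMF, rt → 50 °C
Reagents that add atoms: benzyl bromide, BrCc1ccccc1
Why: Williamson etherification masks the future ring oxygen with a group that is later removed by hydrogenolysis once no alkene is present.

Step 4
Reactants: 4
Product: 5, [4-(benzyloxy)-3-methyl-5-vinylphenoxy]triisopropylsilane
Conditions: Ph3PCH3Br, NaHMDS, THF, 0 °C → rt
Reagents that add atoms: methyltriphenylphosphonium bromide, C[P+](c1ccccc1)(c1ccccc1)c1ccccc1.[Br-]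
Why: Wittig methylenation of a non-enolisable aryl aldehyde.

Step 5
Reactants: 6, but-2-yn-1-ol
Product: 7, (Z)-3-iodobut-2-en-1-ol
Conditions: Red-Al, THF, 0 °C → rt; then I2, −78 → 0 °C
Reagents that add atoms: iodine, II
Why: Hydroxyl-directed trans-hydroalumination gives a cyclic vinyl alanate (Al at C3, cis to CH2O), and iodinolysis with retention fixes the Z geometry.

Step 6
Reactants: 5; 7
Product: 8, (Z)-5-{2-(benzyloxy)-3-methyl-5-[(triisopropylsilyl)oxy]phenyl}-3-methylpent-2-en-1-ol
Conditions: 5, 9-BBN, THF, 0 °C → rt; then 7, Pd(dppf)Cl2 (5 mol%), aq K3PO4, DMF, rt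
Reagents that add atoms: none
Why: B-alkyl Suzuki–Miyaura coupling; anti-Markovnikov hydroboration of the styrene, then sp3–sp2 coupling with retention of the Z geometry.

Step 7
Reactants: 8
Product: 9, [(2S,3R)-3-(2-{2-(benzyloxy)-3-methyl-5-[(triisopropylsilyl)oxy]phenyl}ethyl)-3-methyloxiran-2-yl]methanol
Conditions: Ti(OiPr)4 (10 mol%), L-(+)-DET (12 mol%), TBHP, 4 Å MS, CH2Cl2, −20 °C
Reagents that add atoms: tert-butyl hydroperoxide, CC(C)(C)OO
Why: Catalytic Katsuki–Sharpless asymmetric epoxidation; L-(+)-tartrate delivers oxygen to the same face as with nerol, giving the (2S,3R)-epoxide (about 90–94% ee expected) and setting the first stereocentres.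

Step 8
Reactants: 9
Product: 10, [(2S,3R)-3-(2-{2-hydroxy-3-methyl-5-[(triisopropylsilyl)oxy]phenyl}ethyl)-3-methyloxiran-2-yl]methanol
Conditions: H2 (1 atm), 10% Pd/C, EtOAc, rt
Reagents that add atoms: none
Why: Benzyl ether hydrogenolysis; the substrate has no alkene, and the non-benzylic epoxide and aryl silyl ether are inert.

Step 9
Reactants: 10
Product: 11, (S)-1-{(S)-2,8-dimethyl-6-[(triisopropylsilyl)oxy]chroman-2-yl}ethane-1,2-diol
Conditions: p-TsOH·H2O (5 mol%), CH2Cl2, 0 °C
Reagents that add atoms: none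
Why: Acid-catalysed 6-exo-tet epoxide opening by the phenol at the tertiary carbon (favoured electronically and by ring size) proceeds with inversion, so the (3R)-epoxide carbon becomes the (S)-chroman C2.

Step 10
Reactants: 11
Product: 12, (S)-2,8-dimethyl-6-[(triisopropylsilyl)oxy]chroman-2-carbaldehyde
Conditions: NaIO4, THF/H2O, 0 °C → rt
Reagents that add atoms: none
Why: Periodate glycol cleavage (Malaprade) removes the terminal carbon as formaldehyde; the quaternary α-carbon cannot epimerise.

Step 11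
Reactants: 12
Product: 13, (S)-[(2,8-dimethyl-2-vinylchroman-6-yl)oxy]triisopropylsilane
Conditions: Ph3PCH3Br, NaHMDS, THF, 0 °C → rt
Reagents that add atoms: methyltriphenylphosphonium bromide, C[P+](c1ccccc1)(c1ccccc1)c1ccccc1.[Br-]
Why: Wittig methylenation of a non-enolisable aldehyde, so no elimination or epimerisation pathway exists.

**Side-chain fragment**

Step 12
Reactants: 14, pent-4-yn-1-ol
Product: 15, (E)-5-iodo-4-methylpent-4-en-1-ol
Conditions: AlMe3 (3 eq), Cp2ZrCl2 (0.25 eq), CH2Cl2, 0 °C → rt; then I2, THF, −30 → 0 °C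
Reagents that add atoms: trimethylaluminium, C[Al](C)C; iodine, II
Why: Negishi Zr-catalysed carboalumination adds Me and Al syn across the alkyne, and iodinolysis with retention gives only the E vinyl iodide.

Step 13
Reactants: 15
Product: 16, (E)-5-iodo-4-methylpent-4-enal
Conditions: Dess–Martin periodinane, NaHCO3, CH2Cl2, 0 °C → rt
Reagents that add atoms: none
Why: Dess–Martin oxidation of a primary alcohol; the vinyl iodide is untouched.

Step 14
Reactants: 16
Product: 17, ethyl (2E,6E)-7-iodo-2,6-dimethylhepta-2,6-dienoate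
Conditions: Ph3P=C(CH3)CO2Et, CH2Cl2, rt → 40 °C
Reagents that add atoms: ethyl 2-(triphenylphosphoranylidene)propanoate, CCOC(=O)C(C)=P(c1ccccc1)(c1ccccc1)c1ccccc1
Why: Wittig olefination with a stabilised α-methyl ylide gives the E-trisubstituted enoate (typically >95:5).

Step 15
Reactants: 17
Product: 18, (2E,6E)-7-iodo-2,6-dimethylhepta-2,6-dienoic acid
Conditions: LiOH·H2O, THF/MeOH/H2O, rt; then aq HCl
Reagents that add atoms: lithium hydroxide, [Li+].[OH-]
Why: Ester saponification; neither alkene can migrate under these conditions.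

Step 16
Reactants: 18
Product: 19, ethyl (4E,8E)-9-iodo-4,8-dimethyl-3-oxonona-4,8-dienoate
Conditions: CDI, THF, rt; then KO2CCH2CO2Et, MgCl2, Et3N, rt → 45 °C; aq HCl
Reagents that add atoms: potassium ethyl malonate, CCOC(=O)CC(=O)[O-].[K+]
Why: Masamune–Brooks homologation; the acyl imidazolide C-acylates the magnesium malonate and decarboxylation gives the β-keto ester.

Step 17
Reactants: 19
Product: 20, ethyl (3R,4E,8E)-3-hydroxy-9-iodo-4,8-dimethylnona-4,8-dienoate
Conditions: (R)-selective ketoreductase (KRED), NADP+ (cat.), i-PrOH (15% v/v), phosphate buffer pH 7, 30 °C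
Reagents that add atoms: none
Why: Ketoreductase-catalysed reduction delivers hydride from NADPH to the Si face of the ketone to give the (3R)-alcohol (future C9'), without touching the enone C=C, vinyl iodide or ester.

Step 18
Reactants: 20
Product: 21, ethyl (3R,4E,8E)-3-[(tert-butyldimethylsilyl)oxy]-9-iodo-4,8-dimethylnona-4,8-dienoate
Conditions: TBSOTf, 2,6-lutidine, CH2Cl2, −78 → 0 °C
Reagents that add atoms: tert-butyldimethylsilyl triflate, CC(C)(C)[Si](C)(C)OS(=O)(=O)C(F)(F)F
Why: Silylation of the hindered allylic alcohol under non-basic conditions that cannot cause retro-aldol or elimination.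

Step 19
Reactants: 21
Product: 22, (3R,4E,8E)-3-[(tert-butyldimethylsilyl)oxy]-9-iodo-4,8-dimethylnona-4,8-dienal
Conditions: DIBAL-H (1.1 eq), CH2Cl2, −78 °C; Rochelle salt
Reagents that add atoms: none
Why: Partial ester reduction; the tetrahedral aluminate is stable at −78 °C and releases the aldehyde on work-up.

Step 20
Reactants: 22
Product: 23, tert-butyl{[(5R,6E,10E)-11-iodo-2,6,10-trimethylundeca-2,6,10-trien-5-yl]oxy}dimethylsilane
Conditions: i-PrPPh3I, n-BuLi, THF, 0 °C; then 22, −78 °C → rt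
Reagents that add atoms: isopropyltriphenylphosphonium iodide, CC(C)[P+](c1ccccc1)(c1ccccc1)c1ccccc1.[I-]
Why: Wittig olefination with the isopropylidene ylide builds the prenyl terminus with no geometry issue; low-temperature addition suppresses β-elimination of the silyloxy group.

**Coupling and deprotection**

Step 21
Reactants: 13; 23
Product: 24, tert-butyl{[(5R,6E,10E)-13-{(R)-2,8-dimethyl-6-[(triisopropylsilyl)oxy]chroman-2-yl}-2,6,10-trimethyltrideca-2,6,10-trien-5-yl]oxy}dimethylsilane
Conditions: 13 (1.3 eq), 9-BBN, THF, rt; H2O; then 23, Pd(dppf)Cl2 (10 mol%), AsPh3, Cs2CO3, DMF/H2O, rt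
Reagents that add atoms: none
Why: B-alkyl Suzuki–Miyaura coupling; 9-BBN adds anti-Markovnikov to the vinyl group only (it is quenched before 23 is added), and coupling retains the E geometry without touching either stereocentre.

Step 22
Reactants: 24
Product: 25, sargachromanol C, (R)-2-[(3E,7E,9R)-9-hydroxy-4,8,12-trimethyltrideca-3,7,11-trien-1-yl]-2,8-dimethylchroman-6-ol
Conditions: TBAF (4 eq), THF, 0 °C → rt, under Ar
Reagents that add atoms: none
Why: Fluoride-mediated desilylation removes the aryl TIPS and allylic TBS ethers together under conditions that do not isomerise the trienol.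

**Compound list**
1 | 2-methylhydroquinone | Cc1cc(O)ccc1O | starting material
2 | 2-methyl-4-[(triisopropylsilyl)oxy]phenol | Cc1cc(O[Si](C(C)C)(C(C)C)C(C)C)ccc1O | intermediate
3 | 2-hydroxy-3-methyl-5-[(triisopropylsilyl)oxy]benzaldehyde | Cc1cc(O[Si](C(C)C)(C(C)C)C(C)C)cc(C=O)c1O | intermediate
4 | 2-(benzyloxy)-3-methyl-5-[(triisopropylsilyl)oxy]benzaldehyde | Cc1cc(O[Si](C(C)C)(C(C)C)C(C)C)cc(C=O)c1OCc1ccccc1 | intermediate
5 | [4-(benzyloxy)-3-methyl-5-vinylphenoxy]triisopropylsilane | Cc1cc(O[Si](C(C)C)(C(C)C)C(C)C)cc(C=C)c1OCc1ccccc1 | intermediate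
6 | but-2-yn-1-ol | CC#CCO | starting material
7 | (Z)-3-iodobut-2-en-1-ol | C/C(I)=C/CO | intermediate
8 | (Z)-5-{2-(benzyloxy)-3-methyl-5-[(triisopropylsilyl)oxy]phenyl}-3-methylpent-2-en-1-ol | Cc1cc(O[Si](C(C)C)(C(C)C)C(C)C)cc(CC/C(C)=C\CO)c1OCc1ccccc1 | intermediate
9 | [(2S,3R)-3-(2-{2-(benzyloxy)-3-methyl-5-[(triisopropylsilyl)oxy]phenyl}ethyl)-3-methyloxiran-2-yl]methanol | Cc1cc(O[Si](C(C)C)(C(C)C)C(C)C)cc(CC[C@@]2(C)O[C@H]2CO)c1OCc1ccccc1 | intermediate
10 | [(2S,3R)-3-(2-{2-hydroxy-3-methyl-5-[(triisopropylsilyl)oxy]phenyl}ethyl)-3-methyloxiran-2-yl]methanol | Cc1cc(O[Si](C(C)C)(C(C)C)C(C)C)cc(CC[C@@]2(C)O[C@H]2CO)c1O | intermediate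
11 | (S)-1-{(S)-2,8-dimethyl-6-[(triisopropylsilyl)oxy]chroman-2-yl}ethane-1,2-diol | OC[C@H](O)[C@]1(C)CCc2cc(O[Si](C(C)C)(C(C)C)C(C)C)cc(C)c2O1 | intermediate
12 | (S)-2,8-dimethyl-6-[(triisopropylsilyl)oxy]chroman-2-carbaldehyde | O=C[C@]1(C)CCc2cc(O[Si](C(C)C)(C(C)C)C(C)C)cc(C)c2O1 | intermediate
13 | (S)-[(2,8-dimethyl-2-vinylchroman-6-yl)oxy]triisopropylsilane | C=C[C@]1(C)CCc2cc(O[Si](C(C)C)(C(C)C)C(C)C)cc(C)c2O1 | intermediate
14 | pent-4-yn-1-ol | C#CCCCO | starting material
15 | (E)-5-iodo-4-methylpent-4-en-1-ol | OCCC/C(C)=C/I | intermediate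
16 | (E)-5-iodo-4-methylpent-4-enal | O=CCC/C(C)=C/I | intermediate
17 | ethyl (2E,6E)-7-iodo-2,6-dimethylhepta-2,6-dienoate | CCOC(=O)/C(C)=C/CC/C(C)=C/I | intermediate
18 | (2E,6E)-7-iodo-2,6-dimethylhepta-2,6-dienoic acid | OC(=O)/C(C)=C/CC/C(C)=C/I | intermediate
19 | ethyl (4E,8E)-9-iodo-4,8-dimethyl-3-oxonona-4,8-dienoate | CCOC(=O)CC(=O)/C(C)=C/CC/C(C)=C/I | intermediate
20 | ethyl (3R,4E,8E)-3-hydroxy-9-iodo-4,8-dimethylnona-4,8-dienoate | CCOC(=O)C[C@@H](O)/C(C)=C/CC/C(C)=C/I | intermediate
21 | ethyl (3R,4E,8E)-3-[(tert-butyldimethylsilyl)oxy]-9-iodo-4,8-dimethylnona-4,8-dienoate | CCOC(=O)C[C@@H](O[Si](C)(C)C(C)(C)C)/C(C)=C/CC/C(C)=C/I | intermediate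
22 | (3R,4E,8E)-3-[(tert-butyldimethylsilyl)oxy]-9-iodo-4,8-dimethylnona-4,8-dienal | O=CC[C@@H](O[Si](C)(C)C(C)(C)C)/C(C)=C/CC/C(C)=C/I | intermediate
23 | tert-butyl{[(5R,6E,10E)-11-iodo-2,6,10-trimethylundeca-2,6,10-trien-5-yl]oxy}dimethylsilane | CC(C)=CC[C@@H](O[Si](C)(C)C(C)(C)C)/C(C)=C/CC/C(C)=C/I | intermediate
24 | 6-O-TIPS, 9'-O-TBS sargachromanol C | CC(C)=CC[C@@H](O[Si](C)(C)C(C)(C)C)/C(C)=C/CC/C(C)=C/CC[C@]1(C)CCc2cc(O[Si](C(C)C)(C(C)C)C(C)C)cc(C)c2O1 | intermediate
25 | sargachromanol C | CC(C)=CC[C@@H](O)/C(C)=C/CC/C(C)=C/CC[C@]1(C)CCc2cc(O)cc(C)c2O1 | target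

**Summary**
Total steps: 22.
Longest linear sequence: 12 steps (1–4, 6–11, 21, 22, from 2-methylhydroquinone); the side-chain branch is 11 steps.

Steps most likely to fail:
1. Step 9 (phenol opening of the epoxide at the tertiary carbon): risk of partial SN1 character eroding ee, or Meinwald rearrangement. Fallback: form the ring with retention instead. Open the enantiomeric epoxide (D-(−)-DET) with Red-Al to the tertiary-alcohol 1,3-diol and close the chroman by intramolecular Cu- or Pd-catalysed O-arylation of an ortho-bromo arene analogue, so the C–O bond at the stereocentre is never broken.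
2. Step 17 (ketoreductase on a bulky enone β-keto ester): no panel enzyme may give both high conversion and high ee. Fallback: Luche reduction to racemic 20, then lipase-catalysed kinetic resolution by acyl transfer (vinyl acetate), recycling the unwanted enantiomer by MnO2 oxidation back to 19.
3. Step 21 (B-alkyl Suzuki of a borane next to a quaternary centre with a trisubstituted vinyl iodide): risk of slow transmetalation and protodeboronation. Fallback: move the disconnection to C1'–C2'. Reduce 12 to the chroman-2-ylmethanol, convert to the triflate, alkylate with the lithiated allylic phenyl sulfone of a C2'–C12' chain, then remove the sulfone by Pd-catalysed reduction (LiBHEt3, PdCl2(dppp)).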